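**Retrosynthetic overview**

1. Target 21 comes from bicyclic enone 19 by removing a C6 carbonyl group (Luche reduction, then ionic hydrogenolysis); the C6 ketone is a temporary activating group.
2. Enone 19 comes from open-chain diketo-enone 16: Michael addition C5→C10 closes ring A first, aldol condensation C7=C8 closes ring B second. The enabling feature is that, with C6 as a ketone, ring B (C5–C6–C7=C8(C17)–C9–C10) is a 3-methylcyclohex-2-enone, so C8 is a ketone carbon, C10 the β-carbon of its enone, and C5 and C7 are both α to C6.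
3. Diketone 16 comes from dihydropyranone 12 by 1,2-addition of MeLi (C20) and acid ring-opening, then diacetylation and Wacker oxidation (C6 ketone from a terminal alkene). The pyranone is a temporary ring that carries C2–O and masks the tetrasubstituted enone.
4. Pyranone 12 comes from aldehyde 3 and bis-silyl dienol ether 10 by an enantioselective aldol addition/cyclisation that sets C2; C2 then controls C10.
5. Diene 10 comes from acetylacetone and iodide 7, which is made from (S)-citronellol (C13).

Key step: step 11

Remark: carbons are numbered as in labdanes (C1–C10 decalin, C11–C16 side chain, C17 on C8, C18/C19 on C4, C20 on C10). The enone in 14–16 is drawn Z as formed; its geometry does not matter for step 11.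

**Route**

Step 1
Reactants: 1 2,2-dimethylpent-4-enal
Product: 3 3,3-dimethylhex-5-enal, via enol ether 2 (not isolated)
Conditions: Ph3P(CH2OMe)Cl, KOtBu, THF, 0 °C to rt; then 2 M HCl, THF, rt
Reagents that add atoms: (methoxymethyl)triphenylphosphonium chloride (COC[P+](c1ccccc1)(c1ccccc1)c1ccccc1.[Cl-]); water (O)
Why: Wittig methoxymethylenation of the non-enolisable aldehyde followed by hydrolysis of the enol ether is a standard one-carbon homologation; no stereocentre is formed.

Step 2
Reactants: 4 (S)-citronellol
Product: 5 (S)-citronellyl acetate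
Conditions: Ac2O, pyridine, DMAP (cat.), CH2Cl2, 0 °C to rt
Reagents that add atoms: acetic anhydride (CC(=O)OC(C)=O)
Why: Standard acetylation of the primary alcohol; the acetate survives the oxidative steps that follow.

Step 3
Reactants: 5 (S)-citronellyl acetate
Product: 6 (S)-6-acetoxy-4-methylhexanoic acid
Conditions: RuCl3·xH2O (cat.), NaIO4, EtOAc/MeCN/H2O, rt
Reagents that add atoms: sodium periodate ([Na+].[O-]I(=O)(=O)=O); water (O)
Why: RuO4 generated in the flask cleaves the trisubstituted alkene to the carboxylic acid and acetone (oxidative alkene cleavage) without touching the ester or the remote stereocentre.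

Step 4
Reactants: 6 (S)-6-acetoxy-4-methylhexanoic acid
Product: 7 (R)-5-iodo-3-methylpentyl acetate
Conditions: PhI(OAc)2, I2, cyclohexane, hν, reflux
Reagents that add atoms: iodine (II)
Why: Suárez iododecarboxylation (acyl hypoiodite, radical decarboxylation, iodine transfer) removes one carbon; the stereocentre is not involved and only its descriptor changes.

Step 5
Reactants: 7 (R)-5-iodo-3-methylpentyl acetate; 8 acetylacetone
Product: 9 3-[(3S)-5-acetoxy-3-methylpentyl]pentane-2,4-dione
Conditions: K2CO3, acetone, reflux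
Reagents that add atoms: none
Why: C-alkylation of the acetylacetone enolate by a primary iodide (SN2) under carbonate conditions that spare the acetate.

Step 6
Reactants: 9 3-[(3S)-5-acetoxy-3-methylpentyl]pentane-2,4-dione
Product: 10 3-[(3S)-5-acetoxy-3-methylpentyl]-2,4-bis(trimethylsilyloxy)penta-1,3-diene
Conditions: TMSOTf (2.2 equiv), Et3N, Et2O, 0 °C
Reagents that add atoms: trimethylsilyl trifluoromethanesulfonate (C[Si](C)(C)OS(=O)(=O)C(F)(F)F)
Why: Double O-silylation of the 1,3-diketone gives the 1,3-bis(silyl enol ether), whose unsubstituted terminal CH2 is the nucleophilic site.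

Step 7
Reactants: 3 3,3-dimethylhex-5-enal; 10 3-[(3S)-5-acetoxy-3-methylpentyl]-2,4-bis(trimethylsilyloxy)penta-1,3-diene
Product: 12 (2R)-2-(2,2-dimethylpent-4-en-1-yl)-5-[(3S)-5-acetoxy-3-methylpentyl]-6-methyl-2,3-dihydro-4H-pyran-4-one, via hydroxy diketone 11 (not isolated)
Conditions: Ti(OiPr)4 (10 mol %), (S)-BINOL (20 mol %), 4 Å MS, Et2O, −20 °C; then TFA, CH2Cl2, 0 °C
Reagents that add atoms: none
Why: Keck-type Ti–BINOL-catalysed Mukaiyama aldol addition of the diene terminus to the aldehyde, then acid-induced desilylation and cyclodehydration (formal hetero-Diels–Alder reaction), gives the dihydropyranone; the carbinol centre is set by the chiral Lewis acid, and (S)-BINOL is expected, by analogy with Keck allylations, to give the R centre, which must be confirmed on the first run.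

Step 8
Reactants: 12 (2R)-2-(2,2-dimethylpent-4-en-1-yl)-5-[(3S)-5-acetoxy-3-methylpentyl]-6-methyl-2,3-dihydro-4H-pyran-4-one
Product: 14 (3Z,6R)-6-hydroxy-3-[(3S)-5-hydroxy-3-methylpentyl]-4,8,8-trimethylundeca-3,10-dien-2-one, via pyranol 13 (not isolated)
Conditions: MeLi (5 equiv), THF, −78 to 0 °C; then 1 M HCl, THF, 0 °C
Reagents that add atoms: methyllithium ([Li]C); water (O)
Why: Stork–Danheiser-type sequence: MeLi adds 1,2 to the vinylogous ester carbonyl (the excess also cleaves the primary acetate, which step 9 restores), then acid ionises the tertiary allylic alcohol to a cyclic oxocarbenium ion, water adds at the former enol ether carbon and the hemiketal opens to the enone; the C–O bond at the carbinol centre is never broken, so its configuration is retained.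

Step 9
Reactants: 14 (3Z,6R)-6-hydroxy-3-[(3S)-5-hydroxy-3-methylpentyl]-4,8,8-trimethylundeca-3,10-dien-2-one
Product: 15 (3Z,6R)-6-acetoxy-3-[(3S)-5-acetoxy-3-methylpentyl]-4,8,8-trimethylundeca-3,10-dien-2-one
Conditions: Ac2O, pyridine, rt
Reagents that add atoms: acetic anhydride (CC(=O)OC(C)=O)
Why: Acetylation of the primary and secondary hydroxyl groups drains the open-chain enone from its equilibrium with the cyclic hemiketal, whose tertiary hydroxyl is inert without DMAP.

Step 10
Reactants: 15 (3Z,6R)-6-acetoxy-3-[(3S)-5-acetoxy-3-methylpentyl]-4,8,8-trimethylundeca-3,10-dien-2-one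
Product: 16 (3Z,6R)-6-acetoxy-3-[(3S)-5-acetoxy-3-methylpentyl]-4,8,8-trimethylundec-3-ene-2,10-dione
Conditions: PdCl2 (10 mol %), CuCl, O2 (1 atm), DMF/H2O, rt
Reagents that add atoms: water (O)
Why: Tsuji–Wacker oxidation turns the terminal alkene into the methyl ketone with Markovnikov selectivity; the tetrasubstituted enone alkene and the acetates are inert.

Step 11
Reactants: 16 (3Z,6R)-6-acetoxy-3-[(3S)-5-acetoxy-3-methylpentyl]-4,8,8-trimethylundec-3-ene-2,10-dione
Product: 19 (2R,13S)-2,15-diacetoxylabd-7-en-6-one (ring stereocentres as in the target), via diketone 17 (not isolated), via ketol 18 (not isolated)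
Conditions: TsOH·H2O (1 equiv), toluene, 60 °C then reflux, Dean–Stark
Reagents that add atoms: none
Why: The acid forms the more substituted enol of the C6 methyl ketone (C5=C6) and the O-protonated enone, a hydroxyallyl cation whose positive end is the fully substituted C10; their union is an intramolecular Michael addition that forms C5–C10 and gives diketone 17, whose C7 enol then adds to the C8 ketone and loses water to the conjugated enone, forming C7=C8. The closest known reaction type is the Michael addition–aldol condensation that joins acetone and mesityl oxide to isophorone (a Robinson-type annulation), run here inside one chain. Ring A closes 6-exo-trig at the enone β-carbon, and ring B closes by a 6-(enolendo)-exo-trig aldol addition followed by dehydration. C10 is set in a chair transition state in which the C2 acetoxy group is equatorial (axial it would be syn-axial to a C4 methyl) and the bulky C9 end of the enone is pseudo-equatorial, so the C10 methyl ends up trans to the C2 oxygen; C5 is α to the C6 ketone and equilibrates to the trans ring fusion; C9 is α to C8 before and γ to C6 after closure and is expected to be fixed by enol protonation from the face opposite the C10 methyl, which places the side chain equatorial. The step needs the C5-to-C10 mode and the C7-to-C8 aldol mode: the first is secured because every other Michael or aldol pairing in 16 would give an eight- or ten-membered ring, the second because the C8 carbonyl is far less shielded than the C6 carbonyl, which sits on C5 between two quaternary carbons. Both enone geometries and all C5 and C9 epimers of 17 feed the same product, so the step is stereoconvergent.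

Step 12
Reactants: 19 (2R,13S)-2,15-diacetoxylabd-7-en-6-one
Product: 20 2,15-diacetoxylabd-7-en-6-ol (6-OH cis to the C10 methyl)
Conditions: NaBH4, CeCl3·7H2O, MeOH, −20 °C
Reagents that add atoms: none
Why: Luche 1,2-reduction of the enone; hydride adds from the face opposite the axial methyl groups on C4 and C10, giving the alcohol cis to the angular methyl, and the acetates survive at low temperature.

Step 13
Reactants: 20 2,15-diacetoxylabd-7-en-6-ol
Product: 21 (2R,5R,9R,10R,13S)-labd-7-ene-2,15-diyl diacetate (CNP0220683.1)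
Conditions: Et3SiH (5 equiv), BF3·OEt2 (1.2 equiv), CH2Cl2, −78 to −40 °C
Reagents that add atoms: none
Why: Ionic hydrogenolysis: BF3 ionises the allylic alcohol to the C6–C7–C8 allyl cation and Et3SiH delivers hydride to the secondary terminus C6, which keeps the trisubstituted C7=C8 alkene; no stereocentre is created or touched.

**Compound list**

1 | 2,2-dimethylpent-4-enal | C=CCC(C)(C)C=O | starting material
2 | 1-methoxy-3,3-dimethylhexa-1,5-diene (E/Z mixture) | COC=CC(C)(C)CC=C | intermediate
3 | 3,3-dimethylhex-5-enal | C=CCC(C)(C)CC=O | intermediate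
4 | (S)-citronellol | OCC[C@@H](C)CCC=C(C)C | starting material
5 | (S)-citronellyl acetate | CC(=O)OCC[C@@H](C)CCC=C(C)C | intermediate
6 | (S)-6-acetoxy-4-methylhexanoic acid | CC(=O)OCC[C@@H](C)CCC(=O)O | intermediate
7 | (R)-5-iodo-3-methylpentyl acetate | CC(=O)OCC[C@@H](C)CCI | intermediate
8 | acetylacetone (pentane-2,4-dione) | CC(=O)CC(C)=O | starting material
9 | 3-[(3S)-5-acetoxy-3-methylpentyl]pentane-2,4-dione | CC(=O)C(CC[C@H](C)CCOC(C)=O)C(C)=O | intermediate
10 | 3-[(3S)-5-acetoxy-3-methylpentyl]-2,4-bis(trimethylsilyloxy)penta-1,3-diene (enol ether geometry not defined) | C=C(O[Si](C)(C)C)C(CC[C@H](C)CCOC(C)=O)=C(C)O[Si](C)(C)C | intermediate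
11 | (6R)-6-hydroxy-3-[(3S)-5-acetoxy-3-methylpentyl]-8,8-dimethylundec-10-ene-2,4-dione (C3 epimers) | C=CCC(C)(C)C[C@@H](O)CC(=O)C(CC[C@H](C)CCOC(C)=O)C(C)=O | intermediate
12 | (2R)-2-(2,2-dimethylpent-4-en-1-yl)-5-[(3S)-5-acetoxy-3-methylpentyl]-6-methyl-2,3-dihydro-4H-pyran-4-one | C=CCC(C)(C)C[C@@H]1CC(=O)C(CC[C@H](C)CCOC(C)=O)=C(C)O1 | intermediate
13 | (2R)-2-(2,2-dimethylpent-4-en-1-yl)-5-[(3S)-5-hydroxy-3-methylpentyl]-4,6-dimethyl-3,4-dihydro-2H-pyran-4-ol (C4 epimers) | C=CCC(C)(C)C[C@@H]1CC(C)(O)C(CC[C@H](C)CCO)=C(C)O1 | intermediate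
14 | (3Z,6R)-6-hydroxy-3-[(3S)-5-hydroxy-3-methylpentyl]-4,8,8-trimethylundeca-3,10-dien-2-one | C=CCC(C)(C)C[C@@H](O)C/C(C)=C(\C(C)=O)CC[C@H](C)CCO | intermediate
15 | (3Z,6R)-6-acetoxy-3-[(3S)-5-acetoxy-3-methylpentyl]-4,8,8-trimethylundeca-3,10-dien-2-one | C=CCC(C)(C)C[C@@H](OC(C)=O)C/C(C)=C(\C(C)=O)CC[C@H](C)CCOC(C)=O | intermediate
16 | (3Z,6R)-6-acetoxy-3-[(3S)-5-acetoxy-3-methylpentyl]-4,8,8-trimethylundec-3-ene-2,10-dione | CC(=O)CC(C)(C)C[C@@H](OC(C)=O)C/C(C)=C(\C(C)=O)CC[C@H](C)CCOC(C)=O | intermediate
17 | monocyclic 1,5-diketone (Michael adduct; ring A formed, C2, C10 and C13 as in the target, C5 and C9 as equilibrating epimers) | CC(=O)OCC[C@@H](C)CCC(C(C)=O)[C@]1(C)C[C@H](OC(C)=O)CC(C)(C)C1C(C)=O | intermediate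
18 | 2,15-diacetoxy-8-hydroxylabdan-6-one (aldol; C5, C8 and C9 not yet fixed) | CC(=O)OCC[C@@H](C)CCC1C(C)(O)CC(=O)C2C(C)(C)C[C@@H](OC(C)=O)C[C@@]12C | intermediate
19 | (2R,13S)-2,15-diacetoxylabd-7-en-6-one (5-H and 9-H trans to the C10 methyl, 2-OAc trans to the C10 methyl) | CC(=O)OCC[C@@H](C)CC[C@@H]1C(C)=CC(=O)[C@@H]2C(C)(C)C[C@@H](OC(C)=O)C[C@@]12C | intermediate
20 | 2,15-diacetoxylabd-7-en-6-ol (6-OH cis to the C10 methyl, other centres as in 19) | CC(=O)OCC[C@@H](C)CC[C@@H]1C(C)=C[C@H](O)[C@@H]2C(C)(C)C[C@@H](OC(C)=O)C[C@@]12C | intermediate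
21 | (2R,5R,9R,10R,13S)-labd-7-ene-2,15-diyl diacetate (CNP0220683.1) | CC(=O)OCC[C@@H](C)CC[C@@H]1C(C)=CC[C@@H]2C(C)(C)C[C@@H](OC(C)=O)C[C@@]12C | target

**Totals**

Total step count: 13. Longest linear sequence: 12 steps (4 → 21 through steps 2–13).

**Steps most likely to fail**

1. Step 11. The Michael addition at the tetrasubstituted enone may be slower than acid-induced loss of acetic acid from C2 (enolisation at C1, then ionisation of the allylic acetate). Fallback, from 14 back to 19: 14 is oxidised under the Wacker conditions of step 10 to the keto diol F1. F1 is cyclised with KOtBu in t-BuOH/THF (0 °C to rt) through the enolates to the bicyclic enone diol F2; the two oxygens are then alkoxides and cannot leave. F2 is acetylated (Ac2O, pyridine, DMAP) and the route is rejoined at 19.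

2. Step 13. The allyl cation may take hydride at the tertiary terminus C8 or lose a proton to a diene; in addition, the C9 centre may have been partly epimerised under the acidic conditions of step 11. Fallback, from 19 to 21: 19 is converted with Tf2O and 2,6-di-tert-butyl-4-methylpyridine (CH2Cl2) into the extended dienyl triflate F3. F3 is reduced with Pd(OAc)2, PPh3, Bu3N and HCO2H (DMF, 60 °C) to the homoannular 6,8-diene F4. F4 is hydrogenated in the 1,4-sense with H2 and catalytic tricarbonyl(naphthalene)chromium (THF, 60 °C). Cis addition from the face opposite the axial methyl groups should give C7=C8 and the required C9–H whatever the C9 configuration of 19, arriving at 21.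

3. Step 7. Turnover or facial selectivity of the chiral Lewis acid may suffer with the 3-alkylated diene 10. Fallback, from 3 back to 12: acetylacetone 8 is silylated (TMSOTf, Et3N) to the parent bis-silyl dienol ether F5. F5 and 3 are combined under the Ti(OiPr)4/(S)-BINOL conditions, then TFA, to give the pyranone F6. F6 is iodinated at the α-carbon (I2, pyridine, CH2Cl2) to the iodopyranone F7. F7 is coupled (Negishi, Pd(PPh3)4, THF) with the alkylzinc iodide F8, made from 7 with zinc dust and LiCl, to give 12.

**Further compounds**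

F1 | step 11 | (3Z,6R)-6-hydroxy-3-[(3S)-5-hydroxy-3-methylpentyl]-4,8,8-trimethylundec-3-ene-2,10-dione | CC(=O)CC(C)(C)C[C@@H](O)C/C(C)=C(\C(C)=O)CC[C@H](C)CCO
F2 | step 11 | 2,15-dihydroxylabd-7-en-6-one (stereocentres as in 19) | OCC[C@@H](C)CC[C@@H]1C(C)=CC(=O)[C@@H]2C(C)(C)C[C@@H](O)C[C@@]12C
F3 | step 13 | 2,15-diacetoxylabda-6,8-dien-6-yl trifluoromethanesulfonate | CC(=O)OCC[C@@H](C)CCC1=C(C)C=C(OS(=O)(=O)C(F)(F)F)[C@@H]2C(C)(C)C[C@@H](OC(C)=O)C[C@@]12C
F4 | step 13 | labda-6,8-diene-2,15-diyl diacetate | CC(=O)OCC[C@@H](C)CCC1=C(C)C=C[C@@H]2C(C)(C)C[C@@H](OC(C)=O)C[C@@]12C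
F5 | step 7 | 2,4-bis(trimethylsilyloxy)penta-1,3-diene | C=C(O[Si](C)(C)C)C=C(C)O[Si](C)(C)C
F6 | step 7 | (2R)-2-(2,2-dimethylpent-4-en-1-yl)-6-methyl-2,3-dihydro-4H-pyran-4-one | C=CCC(C)(C)C[C@@H]1CC(=O)C=C(C)O1
F7 | step 7 | (2R)-2-(2,2-dimethylpent-4-en-1-yl)-5-iodo-6-methyl-2,3-dihydro-4H-pyran-4-one | C=CCC(C)(C)C[C@@H]1CC(=O)C(I)=C(C)O1
F8 | step 7 | [(3R)-5-acetoxy-3-methylpentyl]zinc iodide | CC(=O)OCC[C@@H](C)CC[Zn]I
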